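**Strategy.** Everything rests on cutting the two benzylic bonds C7–C8 and C7'–C8'. This leaves the C9–C8–C8'–C9' chain as succinaldehyde and turns each ArCH2 unit into a p-quinone methide, which is possible because C7 and C7' each sit para to the free phenolic OH of a 4-hydroxy-3,5-dimethoxyphenyl ring (rings A and B). In one operation a chiral secondary amine benzylates both alpha carbons of the dialdehyde, making two C–C bonds and both stereocentres (C8, C8') and closing no ring. The precursors are freshly distilled succinaldehyde and a crystalline 4-hydroxybenzyl p-tolyl sulfone that releases the quinone methide under mild base; borohydride then gives the diol.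

Key step: step 3

Remark on the chemistry: lignan numbering is used (C7/C7' benzylic, C8/C8' stereogenic, C9/C9' oxygen-bearing). By the CIP rules the target is (8R,8'R), that is (2R,3R) in butane numbering, and the descriptors are the same in the dialdehyde and the diol because CHO and CH2OH both outrank the neighbouring methine carbon.

## Route

**Step 1**
Reactants: 1 2,5-dimethoxytetrahydrofuran (commercial mixture of cis and trans isomers)
Product: 2 succinaldehyde (butanedial)
Conditions: H2O, 90 °C, 2 h; MeOH distilled off; CH2Cl2 extraction; distillation under reduced pressure; used the same day as a CH2Cl2 solution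
Reagents that add atoms: water, O
Why: Hydrolysis of a cyclic bis-acetal, in which hot water opens both acetal carbons and removal of methanol drives the equilibrium to the dialdehyde; no stereocentre is involved.

**Step 2**
Reactants: 3 4-(hydroxymethyl)-2,6-dimethoxyphenol (syringyl alcohol); 4 sodium 4-methylbenzenesulfinate
Product: 5 2,6-dimethoxy-4-[(4-methylbenzenesulfonyl)methyl]phenol
Conditions: 4 (1.5 equiv), HCO2H–H2O (1:1), 25 °C; filtration, recrystallisation from EtOH
Reagents that add atoms: none
Why: SN1-type S-alkylation of a sulfinate salt, in which acid ionises the electron-rich 4-hydroxybenzylic alcohol to a stabilised benzylic cation that the soft sulfur of the sulfinate captures; any O-bound sulfinate ester should re-ionise under the same conditions and end up as the sulfone.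

**Step 3**
Reactants: 2 succinaldehyde; 5 2,6-dimethoxy-4-[(4-methylbenzenesulfonyl)methyl]phenol
Product: 8 (2R,3R)-2,3-bis[(4-hydroxy-3,5-dimethoxyphenyl)methyl]butanedial, via quinone methide 6 (not isolated), via monobenzylated butanedial 7 (not isolated)
Conditions: (R)-2-[diphenyl(trimethylsilyloxy)methyl]pyrrolidine (20 mol%), 5 (2.4 equiv), powdered K2CO3 (2.6 equiv, in portions), CH2Cl2, 0 °C → 20 °C; cold filtration through Celite, filtrate used at once
Reagents that add atoms: none
Why: Proposed new method: K2CO3 deprotonates the phenol of 5 and the phenoxide expels toluenesulfinate in a 1,6-elimination, so that 6 is released slowly at the solid surface; the anti E-enamine formed from 2 and the (R)-configured catalyst attacks the exocyclic CH2 of 6 through its alpha carbon, rearomatisation of the ring makes the new C7–C8 bond irreversible, hydrolysis of the iminium ion returns the catalyst and 7, and the still unbranched aldehyde end of 7 repeats the cycle to form C7'–C8'. The closest known reaction types are the secondary-amine-catalysed asymmetric 1,6-addition of aldehyde enamines to p-quinone methides and the enamine alkylation of aldehydes with electrophiles unmasked by base from arylsulfonylmethyl arenes; neither has been run twice on one dialdehyde or with a methide carbon that carries two hydrogens. No ring is closed, so no mode of ring closure has to be controlled. Both new stereocentres, C8 and C8', are set by the catalyst: its diphenyl(trimethylsilyloxy)methyl group covers one face of each enamine, the electrophile should therefore reach the Re face of the alpha carbon, which corresponds to R at both centres, and the CH2 terminus of 6 adds no stereocentre of its own. The step needs enantioface selectivity at both ends, C–C bond formation in preference to capture of 6 by sulfinate or phenoxide, and a single benzylation per alpha carbon; the first rests on reagent control, the second on the fact that the sulfinate and phenoxide adducts can revert to 6 under base whereas the C-adduct cannot, and the third on the substrate, because an alpha-branched aldehyde end forms its enamine only slowly. Since the same catalyst face serves both ends, an error in either addition should end up mainly in the separable meso diastereomer and not in the enantiomer of 8.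

**Step 4**
Reactants: 8 (2R,3R)-2,3-bis[(4-hydroxy-3,5-dimethoxyphenyl)methyl]butanedial
Product: 9 5,5'-dimethoxysecoisolariciresinol, (2R,3R)-2,3-bis[(4-hydroxy-3,5-dimethoxyphenyl)methyl]butane-1,4-diol
Conditions: NaBH4 (4 equiv), MeOH–CH2Cl2, −10 → 0 °C; aq NH4Cl; chromatography on silica
Reagents that add atoms: none
Why: Borohydride reduction of both aldehydes to primary alcohols, which at low temperature should be much faster than enolisation, so that C8 and C8' keep the R configuration while phenols and aryl ethers are untouched.

## Compound list

1 | 2,5-dimethoxytetrahydrofuran (cis/trans mixture) | COC1CCC(OC)O1 | starting material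
2 | succinaldehyde (butanedial) | O=CCCC=O | intermediate
3 | 4-(hydroxymethyl)-2,6-dimethoxyphenol | COc1cc(CO)cc(OC)c1O | starting material
4 | sodium 4-methylbenzenesulfinate | Cc1ccc(cc1)S(=O)[O-].[Na+] | starting material
5 | 2,6-dimethoxy-4-[(4-methylbenzenesulfonyl)methyl]phenol | COc1cc(CS(=O)(=O)c2ccc(C)cc2)cc(OC)c1O | intermediate
6 | 2,6-dimethoxy-4-methylidenecyclohexa-2,5-dien-1-one (not isolated) | C=C1C=C(OC)C(=O)C(OC)=C1 | intermediate
7 | (2R)-2-[(4-hydroxy-3,5-dimethoxyphenyl)methyl]butanedial (not isolated) | O=CC[C@H](C=O)Cc1cc(OC)c(O)c(OC)c1 | intermediate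
8 | (2R,3R)-2,3-bis[(4-hydroxy-3,5-dimethoxyphenyl)methyl]butanedial | COc1cc(C[C@@H](C=O)[C@H](C=O)Cc2cc(OC)c(O)c(OC)c2)cc(OC)c1O | intermediate
9 | 5,5'-dimethoxysecoisolariciresinol, (2R,3R)-2,3-bis[(4-hydroxy-3,5-dimethoxyphenyl)methyl]butane-1,4-diol | COc1cc(C[C@@H](CO)[C@H](CO)Cc2cc(OC)c(O)c(OC)c2)cc(OC)c1O | target

Total step count: 4 (steps 1 and 2 prepare the two partners in parallel).
Longest linear sequence: 3 steps (3 → 5 → 8 → 9; the branch 1 → 2 joins at step 3).

## Steps most likely to fail

**Step 3 (Proposed new method).** Several processes may go wrong: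
- amine-catalysed self-aldol oligomerisation of the dialdehyde may outrun benzylation;
- the unhindered quinone methide may oligomerise or be captured at the catalyst nitrogen, which would drain the catalyst;
- the sequence may stop after the first benzylation;
- facial control in the second addition may be poor, because the adjacent new stereocentre can oppose the catalyst, which would raise the share of the meso diastereomer.

Fallback by known chemistry, setting out from 3 and returning to the route at 9:
- O-benzylation of the phenol of 3 (BnBr, K2CO3, acetone, reflux) should give [4-(benzyloxy)-3,5-dimethoxyphenyl]methanol F1.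
- PBr3 in Et2O at 0 °C should convert it into 2-(benzyloxy)-5-(bromomethyl)-1,3-dimethoxybenzene F2.
- Malonic ester alkylation (diethyl malonate, NaH, THF) should give diethyl 2-{[4-(benzyloxy)-3,5-dimethoxyphenyl]methyl}propanedioate F3.
- Saponification and decarboxylation (KOH, EtOH–H2O, reflux; then aq HCl, heat) should give 3-[4-(benzyloxy)-3,5-dimethoxyphenyl]propanoic acid F4.
- Mixed-anhydride acylation of the chiral auxiliary (4S)-4-(propan-2-yl)-1,3-oxazolidin-2-one (pivaloyl chloride, Et3N, LiCl, THF) should give (4S)-3-{3-[4-(benzyloxy)-3,5-dimethoxyphenyl]propanoyl}-4-(propan-2-yl)-1,3-oxazolidin-2-one F5.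
- Oxidative homocoupling of its enolate (LiN(iPr)2, THF, −78 °C; then TiCl4) is a known reaction of 3-arylpropanoyl oxazolidinones. The (4S) auxiliary shields one enolate face at both new centres, so the R,R dimer (2R,3R)-2,3-bis{[4-(benzyloxy)-3,5-dimethoxyphenyl]methyl}-1,4-bis[(4S)-2-oxo-4-(propan-2-yl)-1,3-oxazolidin-3-yl]butane-1,4-dione F6 is expected.
- LiBH4 (THF–MeOH, 0 °C) should remove both auxiliaries reductively to give (2R,3R)-2,3-bis{[4-(benzyloxy)-3,5-dimethoxyphenyl]methyl}butane-1,4-diol F7.
- Hydrogenolysis of the two benzyl ethers (H2, Pd/C, EtOAc–EtOH) should then give 9.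

**Step 4.** Configuration at C8 and C8' may be lost by enolisation in the basic borohydride medium before hydride is delivered, or the half-reduced material may close to a cyclic hemiacetal that is reduced only sluggishly.

Fallback, setting out from 8 and returning at 9: the oxidation level is first raised under buffered, weakly acidic conditions and then lowered. Pinnick oxidation (NaClO2, NaH2PO4, 2-methyl-2-butene, tBuOH–H2O, 0 °C; the alkene scavenger protects the phenol rings from hypochlorite) should give (2R,3R)-2,3-bis[(4-hydroxy-3,5-dimethoxyphenyl)methyl]butanedioic acid F8. This diacid is configurationally robust and can be crystallised, which allows any meso isomer to be removed. BH3·THF (THF, 0 °C → 20 °C) should then reduce both acids to give 9.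

**Step 2.** The benzylic cation may be captured in a Friedel–Crafts reaction by the electron-rich ring of a second molecule, leading to oligomerisation, and the sulfinic acid may disproportionate in the acidic medium.

Fallback, setting out from 3 and returning at 5: the C–S bond is made under basic instead of acidic activation and the sulfur is oxidised afterwards. Heating 3 with 4-methylbenzenethiol in aqueous ethanolic NaOH should expel hydroxide from the phenoxide and pass through transient 6, which the thiolate captures; ring positions ortho and para to the phenoxide oxygen are all occupied, so self-condensation has no easy path. This should give 2,6-dimethoxy-4-{[(4-methylphenyl)sulfanyl]methyl}phenol F9. Oxidation at sulfur (H2O2, Na2WO4 cat., MeOH, 20 °C) should then give 5.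

## Further compounds

F1 | step 3 | [4-(benzyloxy)-3,5-dimethoxyphenyl]methanol | COc1cc(CO)cc(OC)c1OCc1ccccc1
F2 | step 3 | 2-(benzyloxy)-5-(bromomethyl)-1,3-dimethoxybenzene | COc1cc(CBr)cc(OC)c1OCc1ccccc1
F3 | step 3 | diethyl 2-{[4-(benzyloxy)-3,5-dimethoxyphenyl]methyl}propanedioate | CCOC(=O)C(Cc1cc(OC)c(OCc2ccccc2)c(OC)c1)C(=O)OCC
F4 | step 3 | 3-[4-(benzyloxy)-3,5-dimethoxyphenyl]propanoic acid | COc1cc(CCC(=O)O)cc(OC)c1OCc1ccccc1
F5 | step 3 | (4S)-3-{3-[4-(benzyloxy)-3,5-dimethoxyphenyl]propanoyl}-4-(propan-2-yl)-1,3-oxazolidin-2-one | COc1cc(CCC(=O)N2[C@@H](C(C)C)COC2=O)cc(OC)c1OCc1ccccc1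
F6 | step 3 | (2R,3R)-2,3-bis{[4-(benzyloxy)-3,5-dimethoxyphenyl]methyl}-1,4-bis[(4S)-2-oxo-4-(propan-2-yl)-1,3-oxazolidin-3-yl]butane-1,4-dione | COc1cc(C[C@@H](C(=O)N2[C@@H](C(C)C)COC2=O)[C@H](C(=O)N2[C@@H](C(C)C)COC2=O)Cc2cc(OC)c(OCc3ccccc3)c(OC)c2)cc(OC)c1OCc1ccccc1
F7 | step 3 | (2R,3R)-2,3-bis{[4-(benzyloxy)-3,5-dimethoxyphenyl]methyl}butane-1,4-diol | COc1cc(C[C@@H](CO)[C@H](CO)Cc2cc(OC)c(OCc3ccccc3)c(OC)c2)cc(OC)c1OCc1ccccc1
F8 | step 4 | (2R,3R)-2,3-bis[(4-hydroxy-3,5-dimethoxyphenyl)methyl]butanedioic acid | COc1cc(C[C@@H](C(=O)O)[C@H](C(=O)O)Cc2cc(OC)c(O)c(OC)c2)cc(OC)c1O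
F9 | step 2 | 2,6-dimethoxy-4-{[(4-methylphenyl)sulfanyl]methyl}phenol | COc1cc(CSc2ccc(C)cc2)cc(OC)c1O
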